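**Retrosynthetic overview**
- The target comes from acidolysis of a bis-MOM / tert-butyl ester precursor; ring B (the 2H-pyran) is the last ring closed, by 6-endo addition of a C8a–CH2OH onto a C4a ynenone.
- The ynenone comes from Sonogashira coupling of a ring A enol triflate (from a 1,3-dione) with tert-butyl (E)-pent-2-en-4-ynoate.
- Ring A is not built: it is (R)-carvone. The C1 carbon is added by enolate alkylation, and the isopropenyl group is degraded to the C4a oxygen (ozonolysis / Criegee).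
- C6 and C7 are set by Luche reduction, hydroxyl-directed epoxidation, and Ti-mediated opening of the epoxy alcohol at C6 by the aryl acid, which forms the ester trans to the C7–OH.
- The aryl acid comes from 2,3,4-trimethoxy-6-methylbenzaldehyde. Ring order: aryl ring and ring A are bought, ring B is formed in step 13.

Assumption: 4-methoxybenzyl chloromethyl ether (11) is taken as purchasable; ring atoms of carvone-derived compounds carry the target's locants (C1, O2, C3, C4, C4a, C5–C8, C8a), β is the face of the C7 hydroxyl in the target, α the opposite face, PMB = 4-methoxybenzyl, "aroyl" = 2-methoxy-3,4-bis(methoxymethoxy)-6-methylbenzoyl.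

**Step 1**
Reactants: 1 2,3,4-trimethoxy-6-methylbenzaldehyde
Product: 2 2,3,4-trihydroxy-6-methylbenzaldehyde
Conditions: BBr3 (4 equiv), CH2Cl2, −78 °C → rt; H2O
Reagents that add atoms: none
Why: Lewis-acid cleavage of all three aryl methyl ethers gives a triol whose three hydroxyls differ in acidity and hydrogen bonding and can be re-differentiated.

**Step 2**
Reactants: 2 2,3,4-trihydroxy-6-methylbenzaldehyde
Product: 4 2-methoxy-3,4-bis(methoxymethoxy)-6-methylbenzaldehyde, via 2-hydroxy-3,4-bis(methoxymethoxy)-6-methylbenzaldehyde 3 (not isolated)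
Conditions: MOMCl (2.1 equiv), K2CO3, acetone, 0 °C → rt; then MeI, K2CO3, 50 °C
Reagents that add atoms: chloromethyl methyl ether (COCCl); iodomethane (CI)
Why: Williamson etherification follows phenol acidity, so the 4- and 3-OH take MOM while the 2-OH, hydrogen-bonded to the aldehyde, reacts last and is methylated under forcing conditions.

**Step 3**
Reactants: 4 2-methoxy-3,4-bis(methoxymethoxy)-6-methylbenzaldehyde
Product: 5 2-methoxy-3,4-bis(methoxymethoxy)-6-methylbenzoic acid
Conditions: NaClO2, NaH2PO4, 2-methylbut-2-ene, t-BuOH/H2O, rt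
Reagents that add atoms: sodium chlorite ([Na+].[O-]Cl=O)
Why: Pinnick oxidation converts the hindered, electron-rich aldehyde to the acid without touching the MOM ethers, the alkene scavenger removing HOCl.

**Step 4**
Reactants: 6 3-(trimethylsilyl)prop-2-ynal; 7 tert-butyl (triphenylphosphoranylidene)acetate
Product: 9 tert-butyl (E)-pent-2-en-4-ynoate, via tert-butyl (E)-5-(trimethylsilyl)pent-2-en-4-ynoate 8 (not isolated)
Conditions: CH2Cl2, 0 °C → rt; then K2CO3 (cat.), MeOH, 0 °C
Reagents that add atoms: none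
Why: Wittig olefination with a stabilised ylide gives the E-enoate, and carbonate/methanol protodesilylation frees the terminal alkyne.

**Step 5**
Reactants: 10 (R)-(−)-carvone; 11 4-methoxybenzyl chloromethyl ether
Product: 13 (5R,6R)-6-{[(4-methoxybenzyl)oxy]methyl}-2-methyl-5-(prop-1-en-2-yl)cyclohex-2-en-1-one, via carvone lithium dienolate 12 (not isolated)
Conditions: lithium diisopropylamide, THF, −78 °C; then 11, −78 → −40 °C
Reagents that add atoms: none
Why: Kinetic enolate alkylation at the α′ carbon (future C8a) brings in C1 as CH2OPMB, anti to the isopropenyl group; this new centre is later destroyed.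

**Step 6**
Reactants: 13 the alkylated carvone
Product: 14 (1R,5R,6R)-6-{[(4-methoxybenzyl)oxy]methyl}-2-methyl-5-(prop-1-en-2-yl)cyclohex-2-en-1-ol (C8–OH β, cis to isopropenyl)
Conditions: NaBH4, CeCl3·7H2O, MeOH, −20 °C
Reagents that add atoms: none
Why: Luche 1,2-reduction with axial hydride delivery gives the equatorial allylic alcohol cis to the isopropenyl group, which will direct the epoxidation.

**Step 7**
Reactants: 14 the allylic alcohol
Product: 15 C6,C7-β-epoxy alcohol (oxirane cis to the C8 hydroxyl)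
Conditions: VO(acac)2 (3 mol %), t-BuOOH, CH2Cl2, 0 °C → rt
Reagents that add atoms: tert-butyl hydroperoxide (CC(C)(C)OO)
Why: Hydroxyl-directed vanadium-catalysed epoxidation delivers oxygen syn to the C8–OH and only to the allylic alkene, fixing the C7 oxygen on the β face (7S in the target).

**Step 8**
Reactants: 15 the epoxy alcohol; 5 2-methoxy-3,4-bis(methoxymethoxy)-6-methylbenzoic acid
Product: 16 C6 aryl ester triol (C8 β-OH; C7 β-OH, α-CH3; C6 α-O-aroyl; C4a β-isopropenyl; C8a α-CH2OPMB)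
Conditions: Ti(OiPr)4 (1.5 equiv), CH2Cl2, rt → 40 °C
Reagents that add atoms: none
Why: Ti(OiPr)4-mediated opening of a 2,3-epoxy alcohol by a carboxylic acid occurs at the carbon remote from the carbinol (C6), trans-diaxially and with inversion, so the ester is installed α (6R) while the tertiary C7–OH keeps its configuration.

**Step 9**
Reactants: 16 the C6 aryl ester triol
Product: 19 C4a,C8-diol ester (C4a β-OH replaces the isopropenyl of 16), via methoxy hydroperoxide 17 (not isolated), via diacetate 18 (not isolated)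
Conditions: O3, CH2Cl2/MeOH, −78 °C; Ac2O, Et3N, 4-(dimethylamino)pyridine, 0 °C → rt; then K2CO3 (cat.), MeOH, 0 °C
Reagents that add atoms: ozone ([O-][O+]=O)
Why: Ozonolysis in methanol followed by Criegee rearrangement (ring carbon migrates with retention) turns isopropenyl into the C4a acetate, and methanolysis then removes the acetates but not the di-ortho-substituted benzoate.

**Step 10**
Reactants: 19 the C4a,C8-diol ester
Product: 20 (1R,2S)-2-hydroxy-4-{[(4-methoxybenzyl)oxy]methyl}-2-methyl-3,5-dioxocyclohexyl aroate (keto/enol mixture)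
Conditions: Dess–Martin periodinane (2.2 equiv), CH2Cl2, 0 °C → rt
Reagents that add atoms: none
Why: Dess–Martin oxidation converts both secondary carbinols (C8 and C4a) to the enolised 1,3-dione and leaves the tertiary alcohol, PMB ether and esters alone.

**Step 11**
Reactants: 20 the 1,3-dione
Product: 21 (1R,2S)-2-hydroxy-4-{[(4-methoxybenzyl)oxy]methyl}-2-methyl-3-oxo-5-(trifluoromethanesulfonyloxy)cyclohex-4-en-1-yl aroate
Conditions: PhNTf2, Et3N, 4-(dimethylamino)pyridine (cat.), CH2Cl2, 0 °C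
Reagents that add atoms: N-phenylbis(trifluoromethanesulfonimide) (O=S(=O)(N(c1ccccc1)S(=O)(=O)C(F)(F)F)C(F)(F)F)
Why: Enol triflate formation should occur at the less hindered C4a oxygen, since the C8 carbonyl is flanked by the quaternary carbinol, and the mild triflimide spares the tertiary alcohol.

**Step 12**
Reactants: 21 the enol triflate; 9 tert-butyl (E)-pent-2-en-4-ynoate
Product: 22 (1R,2S)-5-[(E)-5-tert-butoxy-5-oxopent-3-en-1-yn-1-yl]-2-hydroxy-4-{[(4-methoxybenzyl)oxy]methyl}-2-methyl-3-oxocyclohex-4-en-1-yl aroate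
Conditions: PdCl2(PPh3)2 (5 mol %), CuI (10 mol %), Et3N, THF, rt
Reagents that add atoms: none
Why: Sonogashira coupling of the electron-poor vinyl triflate with the terminal alkyne forms the C4a–C4 bond and brings in C4, C3 and the acrylate chain.

**Step 13**
Reactants: 22 the ynenone
Product: 24 (6R,7S)-3-[(E)-3-tert-butoxy-3-oxoprop-1-en-1-yl]-7-hydroxy-7-methyl-8-oxo-5,6,7,8-tetrahydro-1H-isochromen-6-yl aroate, via primary alcohol 23 (not isolated)
Conditions: DDQ, CH2Cl2/pH 7 buffer, 0 °C; then Ph3PAuNTf2 (2 mol %), CH2Cl2, rt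
Reagents that add atoms: none
Why: Oxidative PMB cleavage frees the C1 hydroxyl, and gold-catalysed 6-endo-dig hydroalkoxylation at C3 (the alkyne carbon δ to the ketone) closes ring B as the conjugated vinylogous ester.

**Step 14**
Reactants: 24 the protected isochromenone
Product: 25 (E)-3-[(6R,7S)-6-(3,4-dihydroxy-2-methoxy-6-methylbenzoyloxy)-7-hydroxy-7-methyl-8-oxo-5,6,7,8-tetrahydro-1H-isochromen-3-yl]prop-2-enoic acid (target)
Conditions: CF3CO2H/CH2Cl2/H2O, 0 °C → rt
Reagents that add atoms: none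
Why: Acidolysis removes both MOM acetals and the tert-butyl ester (loss of isobutene) in one operation, leaving the hindered aryl ester and both stereocentres untouched.

**Compound list**
1 | 2,3,4-trimethoxy-6-methylbenzaldehyde | COc1cc(C)c(C=O)c(OC)c1OC | starting material
2 | 2,3,4-trihydroxy-6-methylbenzaldehyde | Cc1cc(O)c(O)c(O)c1C=O | intermediate
3 | 2-hydroxy-3,4-bis(methoxymethoxy)-6-methylbenzaldehyde | COCOc1cc(C)c(C=O)c(O)c1OCOC | intermediate (not isolated)
4 | 2-methoxy-3,4-bis(methoxymethoxy)-6-methylbenzaldehyde | COCOc1cc(C)c(C=O)c(OC)c1OCOC | intermediate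
5 | 2-methoxy-3,4-bis(methoxymethoxy)-6-methylbenzoic acid | COCOc1cc(C)c(C(=O)O)c(OC)c1OCOC | intermediate
6 | 3-(trimethylsilyl)prop-2-ynal | C[Si](C)(C)C#CC=O | starting material
7 | tert-butyl (triphenylphosphoranylidene)acetate | CC(C)(C)OC(=O)C=P(c1ccccc1)(c1ccccc1)c1ccccc1 | starting material
8 | tert-butyl (E)-5-(trimethylsilyl)pent-2-en-4-ynoate | CC(C)(C)OC(=O)/C=C/C#C[Si](C)(C)C | intermediate (not isolated)
9 | tert-butyl (E)-pent-2-en-4-ynoate | CC(C)(C)OC(=O)/C=C/C#C | intermediate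
10 | (R)-(−)-carvone, (5R)-2-methyl-5-(prop-1-en-2-yl)cyclohex-2-en-1-one | CC1=CC[C@@H](C(C)=C)CC1=O | starting material
11 | 4-methoxybenzyl chloromethyl ether | COc1ccc(COCCl)cc1 | starting material
12 | lithium dienolate of (R)-carvone (enolised towards C6) | CC1=CC[C@@H](C(C)=C)C=C1O[Li] | intermediate (not isolated)
13 | (5R,6R)-6-{[(4-methoxybenzyl)oxy]methyl}-2-methyl-5-(prop-1-en-2-yl)cyclohex-2-en-1-one (CH2OPMB α, isopropenyl β) | CC1=CC[C@@H](C(C)=C)[C@H](COCc2ccc(OC)cc2)C1=O | intermediate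
14 | (1R,5R,6R)-6-{[(4-methoxybenzyl)oxy]methyl}-2-methyl-5-(prop-1-en-2-yl)cyclohex-2-en-1-ol (C8–OH β) | CC1=CC[C@@H](C(C)=C)[C@H](COCc2ccc(OC)cc2)[C@H]1O | intermediate
15 | 3-{[(4-methoxybenzyl)oxy]methyl}-1-methyl-4-(prop-1-en-2-yl)-7-oxabicyclo[4.1.0]heptan-2-ol; oxirane O, C8–OH and isopropenyl β, CH2OPMB α | C[C@]12O[C@H]1C[C@@H](C(C)=C)[C@H](COCc3ccc(OC)cc3)[C@H]2O | intermediate
16 | cyclohexane triol monoester: C8 β-OH, C7 β-OH/α-CH3, C6 α-O-aroyl, C4a β-isopropenyl, C8a α-CH2OPMB | C[C@]1(O)[C@H](OC(=O)c2c(C)cc(OCOC)c(OCOC)c2OC)C[C@@H](C(C)=C)[C@H](COCc2ccc(OC)cc2)[C@H]1O | intermediate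
17 | methoxy hydroperoxide: 16 with C(CH3)(OCH3)OOH at C4a (both epimers at that carbon) | C[C@]1(O)[C@H](OC(=O)c2c(C)cc(OCOC)c(OCOC)c2OC)C[C@@H](C(C)(OC)OO)[C@H](COCc2ccc(OC)cc2)[C@H]1O | intermediate (not isolated)
18 | diacetate: C4a β-OAc, C8 β-OAc, otherwise as 16 | C[C@]1(O)[C@H](OC(=O)c2c(C)cc(OCOC)c(OCOC)c2OC)C[C@@H](OC(C)=O)[C@H](COCc2ccc(OC)cc2)[C@H]1OC(C)=O | intermediate (not isolated)
19 | triol ester: C4a β-OH, C8 β-OH, C7 β-OH/α-CH3, C6 α-O-aroyl, C8a α-CH2OPMB | C[C@]1(O)[C@H](OC(=O)c2c(C)cc(OCOC)c(OCOC)c2OC)C[C@@H](O)[C@H](COCc2ccc(OC)cc2)[C@H]1O | intermediate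
20 | (1R,2S)-2-hydroxy-4-{[(4-methoxybenzyl)oxy]methyl}-2-methyl-3,5-dioxocyclohexyl 2-methoxy-3,4-bis(methoxymethoxy)-6-methylbenzoate (keto/enol mixture, C4 epimerisable) | C[C@]1(O)[C@H](OC(=O)c2c(C)cc(OCOC)c(OCOC)c2OC)CC(=O)C(COCc2ccc(OC)cc2)C1=O | intermediate
21 | (1R,2S)-2-hydroxy-4-{[(4-methoxybenzyl)oxy]methyl}-2-methyl-3-oxo-5-(trifluoromethanesulfonyloxy)cyclohex-4-en-1-yl 2-methoxy-3,4-bis(methoxymethoxy)-6-methylbenzoate | C[C@]1(O)[C@H](OC(=O)c2c(C)cc(OCOC)c(OCOC)c2OC)CC(OS(=O)(=O)C(F)(F)F)=C(COCc2ccc(OC)cc2)C1=O | intermediate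
22 | (1R,2S)-5-[(E)-5-tert-butoxy-5-oxopent-3-en-1-yn-1-yl]-2-hydroxy-4-{[(4-methoxybenzyl)oxy]methyl}-2-methyl-3-oxocyclohex-4-en-1-yl 2-methoxy-3,4-bis(methoxymethoxy)-6-methylbenzoate | C[C@]1(O)[C@H](OC(=O)c2c(C)cc(OCOC)c(OCOC)c2OC)CC(C#C/C=C/C(=O)OC(C)(C)C)=C(COCc2ccc(OC)cc2)C1=O | intermediate
23 | (1R,2S)-5-[(E)-5-tert-butoxy-5-oxopent-3-en-1-yn-1-yl]-2-hydroxy-4-(hydroxymethyl)-2-methyl-3-oxocyclohex-4-en-1-yl 2-methoxy-3,4-bis(methoxymethoxy)-6-methylbenzoate | C[C@]1(O)[C@H](OC(=O)c2c(C)cc(OCOC)c(OCOC)c2OC)CC(C#C/C=C/C(=O)OC(C)(C)C)=C(CO)C1=O | intermediate (not isolated)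
24 | (6R,7S)-3-[(E)-3-tert-butoxy-3-oxoprop-1-en-1-yl]-7-hydroxy-7-methyl-8-oxo-5,6,7,8-tetrahydro-1H-isochromen-6-yl 2-methoxy-3,4-bis(methoxymethoxy)-6-methylbenzoate | C[C@]1(O)[C@H](OC(=O)c2c(C)cc(OCOC)c(OCOC)c2OC)CC2=C(COC(/C=C/C(=O)OC(C)(C)C)=C2)C1=O | intermediate
25 | (E)-3-[(6R,7S)-6-(3,4-dihydroxy-2-methoxy-6-methylbenzoyloxy)-7-hydroxy-7-methyl-8-oxo-5,6,7,8-tetrahydro-1H-isochromen-3-yl]prop-2-enoic acid | C[C@]1(O)[C@H](OC(=O)c2c(C)cc(O)c(O)c2OC)CC2=C(COC(/C=C/C(=O)O)=C2)C1=O | target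

**Totals**
Total step count: 14. Longest linear sequence: 10 steps (10 → 25, steps 5–14; the arm from 1 through steps 1–3 and 8–14 is equally long).

**Three steps most likely to fail, with fallbacks**

Step 8. A di-ortho-substituted benzoic acid has to open a trisubstituted oxirane next to a quaternary carbon; the reaction may be slow, and isopropoxide transfer or attack at C7 could compete. The fallback sets out from 15 and comes back at 16, and replaces carboxylate opening by hydrolysis followed by acylation. Dess–Martin oxidation of 15 gives the epoxy ketone F1. Aqueous HClO4 in THF opens the oxirane at C6, the carbon remote from the carbonyl and the trans-diaxial position, to give the trans-diol ketone F2. Its only secondary hydroxyl is acylated (Et3N, 4-(dimethylamino)pyridine) with the acid chloride F3, made from 5 and 1-chloro-N,N,2-trimethylprop-1-en-1-amine, to give the keto ester F4. NaBH4/CeCl3 reduction of the C8 ketone returns 16; any C8 epimer converges with 16 at dione 20.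

Step 13. The alkyne sits between two acceptors (the ring enone and the acrylate), so 5-exo attack at C4 or gold-induced side reactions could compete with the 6-endo closure. The fallback sets out from 21 and comes back at 24, and builds the side chain only after ring B exists. Sonogashira coupling of 21 with 3,3-diethoxyprop-1-yne gives the acetal ynenone F5. DDQ removes the PMB group to give the primary alcohol F6, whose alkyne is now polarised by the enone alone, and Ph3PAuNTf2 closes it to the pyran acetal F7. Pyridinium p-toluenesulfonate in wet acetone unmasks the pyran aldehyde F8, and Wittig olefination with ylide 7 gives 24.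

Step 14. The product is a dienol ether / vinylogous ester with a tertiary α-ketol; strong acid may hydrate or open ring B, and MOM-derived cations may alkylate the catechol. The fallback sets out from 22 and comes back at 25, and moves the acidolysis ahead of ring B formation. CF3CO2H/CH2Cl2/H2O on the robust ynenone 22 strips the PMB ether, both MOM groups and the tert-butyl ester to give the seco acid F9. Ring B is then closed last under neutral conditions (Ph3PAuNTf2 or AgOTf, THF), so the acid-sensitive pyran never meets strong acid.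

**Further compounds**
F1 | step 8 | epoxy ketone: C8 ketone of 15 (oxirane and isopropenyl β, CH2OPMB α) | C[C@]12O[C@H]1C[C@@H](C(C)=C)[C@H](COCc3ccc(OC)cc3)C2=O
F2 | step 8 | trans-diol ketone: C8 ketone, C7 β-OH/α-CH3, C6 α-OH, C4a β-isopropenyl, C8a α-CH2OPMB | C[C@]1(O)[C@H](O)C[C@@H](C(C)=C)[C@H](COCc2ccc(OC)cc2)C1=O
F3 | step 8 | 2-methoxy-3,4-bis(methoxymethoxy)-6-methylbenzoyl chloride | COCOc1cc(C)c(C(Cl)=O)c(OC)c1OCOC
F4 | step 8 | keto ester: F2 acylated at the C6 α-oxygen by the aroyl group | C[C@]1(O)[C@H](OC(=O)c2c(C)cc(OCOC)c(OCOC)c2OC)C[C@@H](C(C)=C)[C@H](COCc2ccc(OC)cc2)C1=O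
F5 | step 13 | acetal ynenone: 22 with a 3,3-diethoxyprop-1-yn-1-yl group at C4a | C[C@]1(O)[C@H](OC(=O)c2c(C)cc(OCOC)c(OCOC)c2OC)CC(C#CC(OCC)OCC)=C(COCc2ccc(OC)cc2)C1=O
F6 | step 13 | primary alcohol: F5 without the PMB group | C[C@]1(O)[C@H](OC(=O)c2c(C)cc(OCOC)c(OCOC)c2OC)CC(C#CC(OCC)OCC)=C(CO)C1=O
F7 | step 13 | pyran acetal: (6R,7S)-3-(diethoxymethyl)-7-hydroxy-7-methyl-8-oxo-5,6,7,8-tetrahydro-1H-isochromen-6-yl aroate | C[C@]1(O)[C@H](OC(=O)c2c(C)cc(OCOC)c(OCOC)c2OC)CC2=C(COC(C(OCC)OCC)=C2)C1=O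
F8 | step 13 | pyran aldehyde: (6R,7S)-3-formyl-7-hydroxy-7-methyl-8-oxo-5,6,7,8-tetrahydro-1H-isochromen-6-yl aroate | C[C@]1(O)[C@H](OC(=O)c2c(C)cc(OCOC)c(OCOC)c2OC)CC2=C(COC(C=O)=C2)C1=O
F9 | step 14 | seco acid: (E)-5-[(4R,5S)-4-(3,4-dihydroxy-2-methoxy-6-methylbenzoyloxy)-5-hydroxy-2-(hydroxymethyl)-5-methyl-6-oxocyclohex-1-en-1-yl]pent-2-en-4-ynoic acid | C[C@]1(O)[C@H](OC(=O)c2c(C)cc(O)c(O)c2OC)CC(C#C/C=C/C(=O)O)=C(CO)C1=O
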